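The constants were set for the occasion, and the outcome is calculated.

D.L is the product, and it can fall back to D and L, so ask what share of the dissolved J sits as D.L at the reading.

J 20 mM; E 5.4 mM (held); time 2.0 min

* the D.L standing at 2.0 min, as a percentage of the J charged
* the change that raises the amount of D.L at 2.0 min, in percent of the J charged most ("none" if none brings more than 2 percentage points) (north-west / west / east / north / none)
* amount of D.L at 2.0 min, in percent of the J charged, after east

- north-west: doubling the dissolution coefficient of step 3, all else as stated
- west: doubling the transfer coefficient of step 1, all else as stated
- east: doubling the solubility in step 3, all else as stated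
- north: doubling the saturation concentration of E, all else as stated

    E ⇌ L, rate k1*(csat - [L]) (k1 = 0.018 s⁻¹, csat = 5.4 mM)
    D + L ⇌ D.L (K2 = 330 M⁻¹, k2 = 16 M⁻¹ s⁻¹)
    J ⇌ D, rate k3*(cs3 - [D]) while solid is left; crystals form when [D] > cs3 (cs3 = 12 mM, k3 = 0.047 s⁻¹)
    D ⇌ Q (K4 = 14, k4 = 0.10 s⁻¹)

Start with the solid. Into a solution kept empty, and if the solid never ran out, step 3 could deliver 338% of the charge by 2.0 min, more than the charge, so count the 20 mM as dissolved by then.

But D does not stay D. It turns into Q and back with a relaxation half-life of 0.108 min, far shorter than the run, so freeze that balance at 14 parts of Q to each part of D. Q is the resting state. Call 15.0 the divider: the parts of D and Q together for each part of free D.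

The way back from D.L has a half-life of 0.238 min, shorter than the run, so freeze that too. D.L then stands to free D as 330 M⁻¹ times [L], and its share of the charge is this ratio over the divider plus the ratio.

But [L] is still climbing towards 5.4 mM. Uptake by itself gives 4.78 mM at 2.0 min, on the high side, since D.L holds some of what entered. The ratio is 1.58, so I reckon 9.51%.

Dissolving does not appear in this rule, so keep 9.51% after east. Doubling the saturation gives 17.4%, while west, reckoned with [L] at the full 5.4 mM, gives a share of 10.6%, less than north. So choose north.

The forecast gives 9%, a little below my figure, then north and 8.9% after east, holding that D.L “scales almost directly with dissolved L”.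

The flask gives 8.53%, then north with a gain of 7.3 percentage points, and 7.98% after east.

In the flask at 2.00 min, the step to D.L, taken by itself, relaxes with a half-life of 0.0832 min, short against the 2.0 min of the run, and the [L] of 4.45 mM put through the divider of 15.0 gives 8.92% against 8.53% of D.L standing. In the neighbour flask with 12 mM of J, the [L] of 4.57 mM through the same divider gives 9.14%, and D.L stands at 8.49%.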